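**Retrosynthetic overview**
1. The (Z)-feruloyl ester is made last on the propanol arm by a Still–Gennari olefination of a phosphonoacetate; the three aryl silyl ethers then come off together.
2. The dihydrofuran ring is the only ring the route forms (the four arenes are bought). It is opened at O1–C2 to a carbinol, and this is traced back to the C2 ketone, a deoxybenzoin.
3. Key disconnection C3–CH2: a racemic C3 bromide of the deoxybenzoin is joined to an acyloxymethylzinc iodide that carries the whole p-coumarate, by nickel/chiral pybox enantioconvergent coupling; this sets C3 (S), and C2 (R, trans) follows at ring closure.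
4. Enabling feature: C3 is benzylic to ring A and, with C2 at the ketone level, also α to the C2 carbonyl, so C3–Br gives one planar, doubly stabilised radical from both enantiomers; C2 is benzylic and para to the ring B oxygen, so it later ionises and O1 of ring A closes the ring trans.
5. The deoxybenzoin comes from palladium-catalysed α-arylation of silylated acetovanillone with an iodinated, protected dihydroconiferyl alcohol.

Key step: step 10

Abbreviations: TBS = tert-butyldimethylsilyl, TIPS = triisopropylsilyl, MOM = methoxymethyl.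
Assumption: the pybox ligand is used as the enantiomer that delivers the (S)-ketone 16.
Remark: 20 and 22 are treated as catalogue compounds.

Step 1
Reactants: 1 dihydroconiferyl alcohol
Product: 2 4-(3-hydroxypropyl)-2-iodo-6-methoxyphenol
Conditions: I2, NaHCO3, THF/H2O, 0 °C to rt
Reagents that add atoms: iodine, II
Why: Electrophilic aromatic iodination of the phenol(ate); the para position is blocked and one ortho position carries OMe, so iodine should enter the single free position ortho to OH, and no stereocentre is formed.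

Step 2
Reactants: 2 4-(3-hydroxypropyl)-2-iodo-6-methoxyphenol
Product: 3 3-[3-iodo-5-methoxy-4-(methoxymethoxy)phenyl]propan-1-ol
Conditions: MOMCl, K2CO3, acetone, 0 °C to rt
Reagents that add atoms: chloromethyl methyl ether, COCCl
Why: Williamson-type O-alkylation of the phenoxide only (K2CO3 does not deprotonate the aliphatic alcohol), giving the MOM ether that later serves as the latent O1 nucleophile.

Step 3
Reactants: 3 3-[3-iodo-5-methoxy-4-(methoxymethoxy)phenyl]propan-1-ol
Product: 4 tert-butyl{3-[3-iodo-5-methoxy-4-(methoxymethoxy)phenyl]propoxy}dimethylsilane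
Conditions: TBSCl, imidazole, CH2Cl2, rt
Reagents that add atoms: tert-butyldimethylsilyl chloride, C[Si](C)(Cl)C(C)(C)C
Why: Imidazole-promoted silylation of the primary alcohol, which keeps an alkoxide out of the enolate, zinc and nickel chemistry.

Step 4
Reactants: 5 acetovanillone
Product: 6 1-[3-methoxy-4-(TIPS-oxy)phenyl]ethan-1-one
Conditions: TIPSCl, imidazole, DMF, rt
Reagents that add atoms: triisopropylsilyl chloride, CC(C)[Si](Cl)(C(C)C)C(C)C
Why: Imidazole-promoted silylation of the phenol; the bulky silyl ether should survive phosphate base, amide base and the acid of step 12.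

Step 5
Reactants: 6 1-[3-methoxy-4-(TIPS-oxy)phenyl]ethan-1-one; 4 tert-butyl{3-[3-iodo-5-methoxy-4-(methoxymethoxy)phenyl]propoxy}dimethylsilane
Product: 7 2-{5-[3-(TBS-oxy)propyl]-3-methoxy-2-(methoxymethoxy)phenyl}-1-[3-methoxy-4-(TIPS-oxy)phenyl]ethan-1-one
Conditions: Pd2(dba)3 (2 mol%), Xantphos (4.5 mol%), K3PO4, toluene, 80 °C
Reagents that add atoms: none
Why: Palladium-catalysed α-arylation of a ketone enolate (oxidative addition of zerovalent palladium into C–I, enolate binding, reductive elimination); the acetyl CH3 is the only enolisable site and the wide-bite-angle ligand favours mono-arylation.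

Step 6
Reactants: 7 2-{5-[3-(TBS-oxy)propyl]-3-methoxy-2-(methoxymethoxy)phenyl}-1-[3-methoxy-4-(TIPS-oxy)phenyl]ethan-1-one
Product: 9 rac-2-bromo-2-{5-[3-(TBS-oxy)propyl]-3-methoxy-2-(methoxymethoxy)phenyl}-1-[3-methoxy-4-(TIPS-oxy)phenyl]ethan-1-one, via lithium enolate 8 (not isolated)
Conditions: LiN(SiMe3)2, THF, −78 °C; then NBS, −78 °C
Reagents that add atoms: N-bromosuccinimide, O=C1CCC(=O)N1Br
Why: Enolate bromination at the doubly activated (benzylic, α-keto) CH2 under non-acidic conditions that spare the acetal and silyl ethers; the C3 stereocentre is racemic on purpose because step 10 erases it.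

Step 7
Reactants: 10 (E)-p-coumaric acid
Product: 12 (E)-3-[4-(TBS-oxy)phenyl]acrylic acid, via bis-silylated coumarate 11 (not isolated)
Conditions: TBSCl (2.2 equiv), imidazole, DMF, rt; then AcOH, THF/H2O, rt
Reagents that add atoms: tert-butyldimethylsilyl chloride, C[Si](C)(Cl)C(C)(C)C
Why: Exhaustive silylation followed by selective hydrolysis of the far more labile silyl ester, which leaves the aryl silyl ether.

Step 8
Reactants: 12 (E)-3-[4-(TBS-oxy)phenyl]acrylic acid
Product: 13 chloromethyl (E)-3-[4-(TBS-oxy)phenyl]acrylate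
Conditions: ClCH2OSO2Cl, NaHCO3, Bu4NHSO4 (cat.), CH2Cl2/H2O, 0 °C to rt
Reagents that add atoms: chloromethyl chlorosulfate, ClCOS(=O)(=O)Cl
Why: Phase-transfer O-alkylation of the carboxylate, in which chlorosulfate is the better leaving group so that the chloromethyl ester results.

Step 9
Reactants: 13 chloromethyl (E)-3-[4-(TBS-oxy)phenyl]acrylate
Product: 14 iodomethyl (E)-3-[4-(TBS-oxy)phenyl]acrylate
Conditions: NaI, acetone, rt, dark
Reagents that add atoms: sodium iodide, [Na+].[I-]
Why: Finkelstein halide exchange (SN2), driven by precipitation of NaCl, gives the iodide needed for zinc insertion.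

Step 10
Reactants: 9 rac-2-bromo-2-{5-[3-(TBS-oxy)propyl]-3-methoxy-2-(methoxymethoxy)phenyl}-1-[3-methoxy-4-(TIPS-oxy)phenyl]ethan-1-one; 14 iodomethyl (E)-3-[4-(TBS-oxy)phenyl]acrylate
Product: 16 (2S)-2-{5-[3-(TBS-oxy)propyl]-3-methoxy-2-(methoxymethoxy)phenyl}-3-[3-methoxy-4-(TIPS-oxy)phenyl]-3-oxopropyl (E)-3-[4-(TBS-oxy)phenyl]acrylate, via acyloxymethylzinc iodide 15 (not isolated)
Conditions: 14, Zn dust (activated by BrCH2CH2Br, Me3SiCl), THF, 15 °C; solution decanted from zinc and added to 9, NiCl2·glyme (10 mol%), iPr-pybox (13 mol%, enantiomer giving the drawn configuration of 16), glyme/THF, −30 °C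
Reagents that add atoms: none
Why: Proposed new method: zinc inserts into the C–I bond of 14, turning the natively electrophilic oxymethyl carbon into the nucleophile 15, which transfers its acyloxymethyl group to a pybox-bound nickel centre; monovalent nickel abstracts bromine from either enantiomer of 9 to give the same planar C3 radical (benzylic to ring A and α to the C2 carbonyl), this radical is captured by the chiral alkylnickel species, and reductive elimination from trivalent nickel forms the C3–CH2 bond, so two carbons that are both electrophilic in their precursors are joined. The closest known reaction types are the nickel/pybox-catalysed enantioconvergent Negishi couplings of racemic secondary benzylic bromides with alkylzinc halides and of racemic α-bromo ketones with arylzinc halides, and 15 is the cinnamoyl analogue of known acyloxymethylzinc iodides; new is the use of such an α-acyloxy zinc nucleophile in the enantioconvergent manifold. No ring is closed in this step. The C3 stereocentre (S) is set by the chiral ligand during radical capture and reductive elimination (catalyst control), the configuration of racemic 9 being erased at the radical stage. The step needs chemoselectivity for C3–Br activation over bromine–zinc exchange, over conjugate addition to the cinnamate and over enolisation of the β-acyloxy ketone product (epimerisation, E1cB loss of coumarate); the weak, doubly activated C–Br bond, the non-basic organozinc and −30 °C should secure this.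

Step 11
Reactants: 16 (2S)-2-{5-[3-(TBS-oxy)propyl]-3-methoxy-2-(methoxymethoxy)phenyl}-3-[3-methoxy-4-(TIPS-oxy)phenyl]-3-oxopropyl (E)-3-[4-(TBS-oxy)phenyl]acrylate
Product: 17 (2S)-2-{5-[3-(TBS-oxy)propyl]-3-methoxy-2-(methoxymethoxy)phenyl}-3-hydroxy-3-[3-methoxy-4-(TIPS-oxy)phenyl]propyl (E)-3-[4-(TBS-oxy)phenyl]acrylate (both epimers at the carbinol carbon)
Conditions: NaBH4, CeCl3·7H2O, MeOH/THF, −78 to −40 °C; AcOH quench
Reagents that add atoms: none
Why: Luche-type 1,2-reduction of the aryl ketone; CeCl3 keeps the medium non-basic so the acidic C3–H is not removed (no epimerisation, no E1cB, no acyl shift) and the esters are untouched, while the new carbinol centre is left uncontrolled because step 12 ionises it.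

Step 12
Reactants: 17 (2S)-2-{5-[3-(TBS-oxy)propyl]-3-methoxy-2-(methoxymethoxy)phenyl}-3-hydroxy-3-[3-methoxy-4-(TIPS-oxy)phenyl]propyl (E)-3-[4-(TBS-oxy)phenyl]acrylate
Product: 19 {(2R,3S)-5-(3-hydroxypropyl)-7-methoxy-2-[3-methoxy-4-(TIPS-oxy)phenyl]-2,3-dihydro-1-benzofuran-3-yl}methyl (E)-3-[4-(TBS-oxy)phenyl]acrylate, via cyclised silyl ether 18 (not isolated)
Conditions: TFA, CH2Cl2, −20 to 0 °C; then H2O/THF added, rt; aqueous NaHCO3 work-up
Reagents that add atoms: none
Why: Acid-mediated cyclodehydration through a para-quinone-methide-like benzylic cation: C2–OH ionises because C2 is para to the silyloxy group of ring B, O1 of ring A (as the MOM ether oxygen, which then sheds its methoxymethyl group, or as the phenol freed by the same acid) closes the dihydrofuran ring in a 5-exo-trig mode, and C2 is set trans to the C3 substituent under thermodynamic control by the untouched C3 centre, giving (2R,3S); the wet acid then cleaves the primary silyl ether while the aryl silyl ethers stay.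

Step 13
Reactants: 19 {(2R,3S)-5-(3-hydroxypropyl)-7-methoxy-2-[3-methoxy-4-(TIPS-oxy)phenyl]-2,3-dihydro-1-benzofuran-3-yl}methyl (E)-3-[4-(TBS-oxy)phenyl]acrylate; 20 2-[bis(2,2,2-trifluoroethoxy)phosphoryl]acetic acid
Product: 21 3-{(2R,3S)-3-({[(E)-3-[4-(TBS-oxy)phenyl]acryloyl]oxy}methyl)-7-methoxy-2-[3-methoxy-4-(TIPS-oxy)phenyl]-2,3-dihydro-1-benzofuran-5-yl}propyl 2-[bis(2,2,2-trifluoroethoxy)phosphoryl]acetate
Conditions: EDC·HCl, DMAP (cat.), CH2Cl2, 0 °C to rt
Reagents that add atoms: none
Why: Carbodiimide (Steglich) esterification of the only free hydroxyl group.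

Step 14
Reactants: 21 3-{(2R,3S)-3-({[(E)-3-[4-(TBS-oxy)phenyl]acryloyl]oxy}methyl)-7-methoxy-2-[3-methoxy-4-(TIPS-oxy)phenyl]-2,3-dihydro-1-benzofuran-5-yl}propyl 2-[bis(2,2,2-trifluoroethoxy)phosphoryl]acetate; 22 4-(TBS-oxy)-3-methoxybenzaldehyde
Product: 24 3-{(2R,3S)-3-({[(E)-3-[4-(TBS-oxy)phenyl]acryloyl]oxy}methyl)-7-methoxy-2-[3-methoxy-4-(TIPS-oxy)phenyl]-2,3-dihydro-1-benzofuran-5-yl}propyl (Z)-3-[3-methoxy-4-(TBS-oxy)phenyl]acrylate, via potassium phosphonate carbanion 23 (not isolated)
Conditions: KN(SiMe3)2, 18-crown-6, THF, −78 °C; then 22, −78 °C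
Reagents that add atoms: none
Why: Still–Gennari variant of the Horner–Wadsworth–Emmons olefination: the electron-poor bis(trifluoroethyl) phosphonate and the crown-separated potassium ion make elimination from the kinetic adduct fast, so the (Z)-alkene should dominate, and the stabilised carbanion at −78 °C leaves the other esters and both stereocentres alone.

Step 15
Reactants: 24 3-{(2R,3S)-3-({[(E)-3-[4-(TBS-oxy)phenyl]acryloyl]oxy}methyl)-7-methoxy-2-[3-methoxy-4-(TIPS-oxy)phenyl]-2,3-dihydro-1-benzofuran-5-yl}propyl (Z)-3-[3-methoxy-4-(TBS-oxy)phenyl]acrylate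
Product: 25 3-{(2R,3S)-2-(4-hydroxy-3-methoxyphenyl)-3-({[(E)-3-(4-hydroxyphenyl)acryloyl]oxy}methyl)-7-methoxy-2,3-dihydro-1-benzofuran-5-yl}propyl (Z)-3-(4-hydroxy-3-methoxyphenyl)acrylate (CNP0267960.2)
Conditions: Bu4NF, AcOH, THF, 0 °C, dark
Reagents that add atoms: none
Why: Fluoride-induced cleavage of the three aryl silyl ethers; acetic acid keeps the phenols protonated so that neither ester is cleaved, the (Z)-alkene is not isomerised and the ring B phenoxide cannot reopen the dihydrofuran ring.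

**Compound list**
1 | dihydroconiferyl alcohol, 4-(3-hydroxypropyl)-2-methoxyphenol | COc1cc(CCCO)ccc1O | starting material
2 | 4-(3-hydroxypropyl)-2-iodo-6-methoxyphenol | COc1cc(CCCO)cc(I)c1O | intermediate
3 | 3-[3-iodo-5-methoxy-4-(methoxymethoxy)phenyl]propan-1-ol | COCOc1c(I)cc(CCCO)cc1OC | intermediate
4 | tert-butyl{3-[3-iodo-5-methoxy-4-(methoxymethoxy)phenyl]propoxy}dimethylsilane | COCOc1c(I)cc(CCCO[Si](C)(C)C(C)(C)C)cc1OC | intermediate
5 | acetovanillone, 1-(4-hydroxy-3-methoxyphenyl)ethan-1-one | CC(=O)c1ccc(O)c(OC)c1 | starting material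
6 | 1-[3-methoxy-4-(TIPS-oxy)phenyl]ethan-1-one | CC(=O)c1ccc(O[Si](C(C)C)(C(C)C)C(C)C)c(OC)c1 | intermediate
7 | deoxybenzoin, 2-{5-[3-(TBS-oxy)propyl]-3-methoxy-2-(methoxymethoxy)phenyl}-1-[3-methoxy-4-(TIPS-oxy)phenyl]ethan-1-one | COCOc1c(OC)cc(CCCO[Si](C)(C)C(C)(C)C)cc1CC(=O)c1ccc(O[Si](C(C)C)(C(C)C)C(C)C)c(OC)c1 | intermediate
8 | lithium enolate of 7 | COCOc1c(OC)cc(CCCO[Si](C)(C)C(C)(C)C)cc1C=C(O[Li])c1ccc(O[Si](C(C)C)(C(C)C)C(C)C)c(OC)c1 | intermediate (not isolated)
9 | racemic α-bromo ketone, bromine on the carbon between ring A and the carbonyl | COCOc1c(OC)cc(CCCO[Si](C)(C)C(C)(C)C)cc1C(Br)C(=O)c1ccc(O[Si](C(C)C)(C(C)C)C(C)C)c(OC)c1 | intermediate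
10 | (E)-p-coumaric acid | O=C(O)/C=C/c1ccc(O)cc1 | starting material
11 | TBS (E)-3-[4-(TBS-oxy)phenyl]acrylate (silyl ester and silyl ether) | O=C(O[Si](C)(C)C(C)(C)C)/C=C/c1ccc(O[Si](C)(C)C(C)(C)C)cc1 | intermediate (not isolated)
12 | (E)-3-[4-(TBS-oxy)phenyl]acrylic acid | O=C(O)/C=C/c1ccc(O[Si](C)(C)C(C)(C)C)cc1 | intermediate
13 | chloromethyl (E)-3-[4-(TBS-oxy)phenyl]acrylate | O=C(OCCl)/C=C/c1ccc(O[Si](C)(C)C(C)(C)C)cc1 | intermediate
14 | iodomethyl (E)-3-[4-(TBS-oxy)phenyl]acrylate | O=C(OCI)/C=C/c1ccc(O[Si](C)(C)C(C)(C)C)cc1 | intermediate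
15 | ({(E)-3-[4-(TBS-oxy)phenyl]acryloyl}oxy)methylzinc iodide | O=C(OC[Zn]I)/C=C/c1ccc(O[Si](C)(C)C(C)(C)C)cc1 | intermediate (not isolated)
16 | (S)-ketone, (2S)-2-(ring A aryl)-3-(ring B aryl)-3-oxopropyl (E)-4-O-TBS-p-coumarate | COCOc1c(OC)cc(CCCO[Si](C)(C)C(C)(C)C)cc1[C@@H](COC(=O)/C=C/c1ccc(O[Si](C)(C)C(C)(C)C)cc1)C(=O)c1ccc(O[Si](C(C)C)(C(C)C)C(C)C)c(OC)c1 | intermediate
17 | carbinol from 16, (S) at the carbon bearing ring A, both epimers at the carbinol carbon | COCOc1c(OC)cc(CCCO[Si](C)(C)C(C)(C)C)cc1[C@@H](COC(=O)/C=C/c1ccc(O[Si](C)(C)C(C)(C)C)cc1)C(O)c1ccc(O[Si](C(C)C)(C(C)C)C(C)C)c(OC)c1 | intermediate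
18 | (2R,3S)-trans-dihydrobenzofuran with primary TBS ether, ring B TIPS ether and coumarate TBS ether | CC(C)(C)[Si](C)(C)OCCCc1cc(OC)c2c(c1)[C@@H](COC(=O)/C=C/c1ccc(O[Si](C)(C)C(C)(C)C)cc1)[C@H](c1ccc(O[Si](C(C)C)(C(C)C)C(C)C)c(OC)c1)O2 | intermediate (not isolated)
19 | (2R,3S)-trans-dihydrobenzofuran with free 3-hydroxypropyl arm | OCCCc1cc(OC)c2c(c1)[C@@H](COC(=O)/C=C/c1ccc(O[Si](C)(C)C(C)(C)C)cc1)[C@H](c1ccc(O[Si](C(C)C)(C(C)C)C(C)C)c(OC)c1)O2 | intermediate
20 | 2-[bis(2,2,2-trifluoroethoxy)phosphoryl]acetic acid | O=C(O)CP(=O)(OCC(F)(F)F)OCC(F)(F)F | starting material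
21 | phosphonoacetate ester of 19 | O=C(CP(=O)(OCC(F)(F)F)OCC(F)(F)F)OCCCc1cc(OC)c2c(c1)[C@@H](COC(=O)/C=C/c1ccc(O[Si](C)(C)C(C)(C)C)cc1)[C@H](c1ccc(O[Si](C(C)C)(C(C)C)C(C)C)c(OC)c1)O2 | intermediate
22 | 4-(TBS-oxy)-3-methoxybenzaldehyde | COc1cc(C=O)ccc1O[Si](C)(C)C(C)(C)C | starting material
23 | potassium carbanion of 21 (deprotonated between P and C=O) | [K+].O=C([CH-]P(=O)(OCC(F)(F)F)OCC(F)(F)F)OCCCc1cc(OC)c2c(c1)[C@@H](COC(=O)/C=C/c1ccc(O[Si](C)(C)C(C)(C)C)cc1)[C@H](c1ccc(O[Si](C(C)C)(C(C)C)C(C)C)c(OC)c1)O2 | intermediate (not isolated)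
24 | tris-silyl ether of the target, (Z)-ferulate and (E)-coumarate in place | COc1cc(/C=C\C(=O)OCCCc2cc(OC)c3c(c2)[C@@H](COC(=O)/C=C/c2ccc(O[Si](C)(C)C(C)(C)C)cc2)[C@H](c2ccc(O[Si](C(C)C)(C(C)C)C(C)C)c(OC)c2)O3)ccc1O[Si](C)(C)C(C)(C)C | intermediate
25 | CNP0267960.2, (2R,3S) | COc1cc(/C=C\C(=O)OCCCc2cc(OC)c3c(c2)[C@@H](COC(=O)/C=C/c2ccc(O)cc2)[C@H](c2ccc(O)c(OC)c2)O3)ccc1O | target

**Count**
Total steps: 15. Longest linear sequence: 11 (steps 1, 2, 3, 5, 6, 10, 11, 12, 13, 14, 15).

**Steps most likely to fail**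

Step 10. What may go wrong: transfer of the α-acyloxymethyl group from zinc to nickel may be slow, bromine–zinc exchange may turn 9 into a zinc enolate, or the catalyst may discriminate the faces of the C3 radical poorly. The fallback uses known chemistry and makes the C3–CH2 bond with formaldehyde in natural polarity. It sets out from 7: LiN(SiMe3)2 and Me3SiCl give the (Z)-trimethylsilyl enol ether F1. A Mukaiyama-type aldol with aqueous formaldehyde, catalysed by Sc(OTf)3 and a chiral 2,2'-bipyridine diol ligand (catalytic asymmetric hydroxymethylation of ketone silicon enolates; the ligand antipode is chosen for S), should give the (S)-hydroxymethyl ketone F2. Steglich esterification of F2 with acid 12 (DCC, DMAP·TsOH, 0 °C) comes back to the route at 16.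

Step 12. What may go wrong: after ionisation at C2, loss of the C3 proton to a stilbene may compete with ring closure and would erode the C3 configuration, and the released methoxymethyl cation may alkylate the electron-rich rings. The fallback avoids the free cation and sets out from 16. Corey–Bakshi–Shibata reduction (2-methyl-CBS-oxazaborolidine of the appropriate handedness, BH3·SMe2, −30 °C) should give the single carbinol epimer F3, (S) at the carbinol carbon. MgBr2·OEt2 and BuSH in Et2O remove the MOM group without ionising acid to give the phenol F4. Mitsunobu etherification (PPh3, DIAD, THF, 0 °C) closes the ring with inversion at C2 and comes back to the route at 18, whose primary silyl ether is then cleaved as in the second stage of step 12.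

Step 14. What may go wrong: Z-selectivity may be incomplete with the electron-rich aldehyde, or the alkene may drift from Z to E. The fallback builds the cis-alkene by semihydrogenation; it sets out from 19 and replaces steps 13 and 14. DCC-mediated esterification with propiolic acid at −20 °C gives the propiolate F5. Sonogashira coupling (PdCl2(PPh3)2, CuI, iPr2NEt, THF, rt) with tert-butyl(4-iodo-2-methoxyphenoxy)dimethylsilane F6 (from 4-iodo-2-methoxyphenol, TBSCl, imidazole) gives the arylpropiolate F7. Semihydrogenation over Pd/CaCO3 poisoned with Pb(OAc)2 and quinoline (H2, 1 atm, EtOAc) comes back to the route at 24.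

**Further compounds**
F1 | step 10 | (Z)-trimethylsilyl enol ether of 7 | COCOc1c(OC)cc(CCCO[Si](C)(C)C(C)(C)C)cc1/C=C(\O[Si](C)(C)C)c1ccc(O[Si](C(C)C)(C(C)C)C(C)C)c(OC)c1
F2 | step 10 | (S)-3-hydroxy-2-(ring A aryl)-1-(ring B aryl)propan-1-one | COCOc1c(OC)cc(CCCO[Si](C)(C)C(C)(C)C)cc1[C@@H](CO)C(=O)c1ccc(O[Si](C(C)C)(C(C)C)C(C)C)c(OC)c1
F3 | step 12 | single carbinol epimer of 17, (S) at the carbinol carbon and (S) at the carbon bearing ring A | COCOc1c(OC)cc(CCCO[Si](C)(C)C(C)(C)C)cc1[C@@H](COC(=O)/C=C/c1ccc(O[Si](C)(C)C(C)(C)C)cc1)[C@H](O)c1ccc(O[Si](C(C)C)(C(C)C)C(C)C)c(OC)c1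
F4 | step 12 | free ring A phenol from F3 | Oc1c(OC)cc(CCCO[Si](C)(C)C(C)(C)C)cc1[C@@H](COC(=O)/C=C/c1ccc(O[Si](C)(C)C(C)(C)C)cc1)[C@H](O)c1ccc(O[Si](C(C)C)(C(C)C)C(C)C)c(OC)c1
F5 | step 14 | propiolate ester of 19 | C#CC(=O)OCCCc1cc(OC)c2c(c1)[C@@H](COC(=O)/C=C/c1ccc(O[Si](C)(C)C(C)(C)C)cc1)[C@H](c1ccc(O[Si](C(C)C)(C(C)C)C(C)C)c(OC)c1)O2
F6 | step 14 | tert-butyl(4-iodo-2-methoxyphenoxy)dimethylsilane | COc1cc(I)ccc1O[Si](C)(C)C(C)(C)C
F7 | step 14 | 3-[3-methoxy-4-(TBS-oxy)phenyl]propiolate ester of 19 | COc1cc(C#CC(=O)OCCCc2cc(OC)c3c(c2)[C@@H](COC(=O)/C=C/c2ccc(O[Si](C)(C)C(C)(C)C)cc2)[C@H](c2ccc(O[Si](C(C)C)(C(C)C)C(C)C)c(OC)c2)O3)ccc1O[Si](C)(C)C(C)(C)C
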